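## Retrosynthetic overview

1. Last bond: C(sp3)–C(sp2) between the dioxane side chain and ring A, by B-alkyl Suzuki coupling of a 6-vinyl-1,2-dioxane ester with a cis-fused bicyclic enol triflate; no stereocentre is involved.
2. Enol triflate ⇐ cis-fused 1,1,3,6-tetramethyl-octalin-2-one ⇐ acyclic (Z)-diene/vinyl ketone: ring A (the ring with the CMe2 group) and ring B (the methylcyclohexene) are closed together by one thermal intramolecular Diels–Alder reaction. The ketone α-methyl centre relays the absolute configuration to both ring-fusion carbons and is erased in the triflate.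
3. Triene ketone ⇐ Evans alkylation with (Z)-1,3-dichloropropene, Negishi coupling, Weinreb amide, reverse prenylation.
4. Dioxane (C3 carries the propanoate, C6 is quaternary): C2–C3 bond by a chiral titanium enolate adding to a cyclic peroxycarbenium ion; ring by peroxy-hemiacetal closure of a 4-hydroperoxy aldehyde; C6 from geraniol by Sharpless epoxidation and perhydrolysis with inversion; glycol cleavage and Wittig reaction give the vinyl group.
5. Ring order: rings A and B together (step 5); the 1,2-dioxane ring separately (step 9); the two halves are joined in step 14.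

Assumption: the target is taken as drawn, (2R,3R,6R) in the dioxane part and (4aR,8aS), cis-fused, in the decalin; Grignard solutions, 9-BBN and anhydrous tBuOOH count as commercial.

## Route

Step 1
Reactants: 1 (4S)-4-benzyl-3-propanoyl-1,3-oxazolidin-2-one; 2 (Z)-1,3-dichloroprop-1-ene
Product: 4 (4S)-4-benzyl-3-[(2R,4Z)-5-chloro-2-methylpent-4-enoyl]-1,3-oxazolidin-2-one, via sodium enolate 3 (not isolated)
Conditions: NaN(SiMe3)2, THF, −78 °C; then 2 (3 equiv), NaI (10 mol %), −78 → −40 °C
Reagents that add atoms: none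
Why: Evans asymmetric alkylation, in which the chelated sodium (Z)-enolate is alkylated by SN2 at the allylic CH2Cl of 2 on the face opposite the benzyl group, setting the (2R) methyl-bearing centre, while the vinylic C–Cl bond is inert and keeps its Z geometry.

Step 2
Reactants: 4 (4S)-4-benzyl-3-[(2R,4Z)-5-chloro-2-methylpent-4-enoyl]-1,3-oxazolidin-2-one
Product: 5 (4S)-4-benzyl-3-[(2R,4Z)-2,6-dimethylhepta-4,6-dienoyl]-1,3-oxazolidin-2-one
Conditions: CH2=C(CH3)MgBr + ZnCl2, THF, 0 °C; then 4, Pd(P(tBu)3)2 (3 mol %), THF/NMP, 50 °C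
Reagents that add atoms: isopropenylmagnesium bromide, CC(=C)[Mg]Br
Why: Negishi cross-coupling, in which the palladium catalyst inserts into the alkenyl C–Cl bond and couples with the alkenylzinc reagent with retention of the Z geometry, the organozinc neither attacking the imide nor enolising the α-centre, and no stereocentre is formed.

Step 3
Reactants: 5 (4S)-4-benzyl-3-[(2R,4Z)-2,6-dimethylhepta-4,6-dienoyl]-1,3-oxazolidin-2-one
Product: 6 (2R,4Z)-N-methoxy-N,2,6-trimethylhepta-4,6-dienamide
Conditions: MeNH(OMe)·HCl, AlMe3, CH2Cl2, 0 °C → rt; Rochelle salt work-up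
Reagents that add atoms: N,O-dimethylhydroxylamine hydrochloride, CNOC.Cl
Why: Weinreb transamidation of the N-acyl oxazolidinone by the aluminium amide at the exocyclic carbonyl, a non-basic acyl transfer that leaves the (2R) centre and the Z-diene untouched.

Step 4
Reactants: 6 (2R,4Z)-N-methoxy-N,2,6-trimethylhepta-4,6-dienamide
Product: 8 (5R,7Z)-3,3,5,9-tetramethyldeca-1,7,9-trien-4-one, via magnesium hemiaminal chelate 7 (not isolated)
Conditions: (CH3)2C=CHCH2MgCl (1.5 equiv), THF, −78 → 0 °C; aq NH4Cl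
Reagents that add atoms: prenylmagnesium chloride, CC(C)=CC[Mg]Cl
Why: Weinreb ketone synthesis with an allylic Grignard reagent that adds through its γ-carbon (SE2′, six-membered transition state) to give the reverse-prenyl ketone, the chelate 7 preventing over-addition and enolisation so that the α-centre survives, and the new quaternary carbon keeps the vinyl group out of conjugation.

Step 5
Reactants: 8 (5R,7Z)-3,3,5,9-tetramethyldeca-1,7,9-trien-4-one
Product: 9 (3R,4aR,8aS)-1,1,3,6-tetramethyl-3,4,4a,7,8,8a-hexahydronaphthalen-2(1H)-one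
Conditions: toluene (0.01 M), BHT (5 mol %), sealed tube, 165 °C, 36 h
Reagents that add atoms: none
Why: Thermal type 1 intramolecular Diels–Alder reaction of a 1,7,9-decatriene that closes rings A and B together, in which the Z-diene can reach only the cis-fused transition state (an E-diene would have to sit axial, syn to an axial methyl of the CMe2 group, and would give the trans isomer) and the α-methyl group must be equatorial in the chair-like tether to avoid a syn-pentane clash with that same axial methyl, which selects the diene face and sets (4aR,8aS).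

Step 6
Reactants: 9 (3R,4aR,8aS)-1,1,3,6-tetramethyl-3,4,4a,7,8,8a-hexahydronaphthalen-2(1H)-one
Product: 11 (4aR,8aS)-1,1,3,6-tetramethyl-1,4,4a,7,8,8a-hexahydronaphthalen-2-yl trifluoromethanesulfonate, via potassium enolate 10 (not isolated)
Conditions: KN(SiMe3)2, THF, −78 → 0 °C; PhNTf2, −78 °C → rt
Reagents that add atoms: N-phenylbis(trifluoromethanesulfonimide), FC(F)(F)S(=O)(=O)N(c1ccccc1)S(=O)(=O)C(F)(F)F
Why: Enol triflate formation, in which the ketone has a single α-hydrogen (C3) so only one enolate can form, O-triflation erases the relay stereocentre and fixes the tetrasubstituted C2=C3 alkene, and 4a and 8a are untouched.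

Step 7
Reactants: 12 geraniol
Product: 13 [(2R,3R)-3-methyl-3-(4-methylpent-3-en-1-yl)oxiran-2-yl]methanol
Conditions: Ti(OiPr)4 (5 mol %), D-(−)-diethyl tartrate (7 mol %), tBuOOH, 4 Å MS, CH2Cl2, −20 °C
Reagents that add atoms: tert-butyl hydroperoxide, CC(C)(C)OO
Why: Sharpless asymmetric epoxidation, in which the titanium tartrate complex epoxidises only the allylic alkene and the D-(−)-tartrate delivers oxygen to the face that gives the (2R,3R)-epoxide (about 95% ee).

Step 8
Reactants: 13 [(2R,3R)-3-methyl-3-(4-methylpent-3-en-1-yl)oxiran-2-yl]methanol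
Product: 14 (2R,3S)-3-hydroperoxy-3,7-dimethyloct-6-ene-1,2-diol
Conditions: H2O2 (anhydrous, in Et2O, 10 equiv), H3PMo12O40 (2 mol %), Et2O, 0 °C → rt
Reagents that add atoms: hydrogen peroxide, OO
Why: Acid-catalysed perhydrolysis of a 2,3-epoxy alcohol (borderline SN2 epoxide opening), in which H2O2 attacks the tertiary C3 anti to the oxirane oxygen so that C3 is inverted to (3S), C2 is untouched, and the large excess of H2O2 outruns participation of the remote alkene.

Step 9
Reactants: 14 (2R,3S)-3-hydroperoxy-3,7-dimethyloct-6-ene-1,2-diol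
Product: 17 (6S)-6-[(1R)-1,2-bis(acetyloxy)ethyl]-6-methyl-1,2-dioxan-3-yl acetate, via hydroperoxy aldehyde 15 (not isolated), via peroxy-hemiacetal 16 (not isolated)
Conditions: O3, pyridine (3 equiv), CH2Cl2, −78 °C; N2 purge, −20 °C; then Ac2O, DMAP (cat), 0 °C
Reagents that add atoms: ozone, [O-][O+]=O; acetic anhydride, CC(=O)OC(C)=O
Why: Pyridine-mediated ozonolysis of the only alkene gives aldehyde 15 without a reductant so the hydroperoxide survives, 15 closes to the six-membered peroxy-hemiacetal 16 (this forms the 1,2-dioxane ring, hydroperoxides adding to aldehydes far more strongly than alcohols) and acetylation traps all three hydroxyls, C6 being untouched and the C3 mixture being erased in step 10.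

Step 10
Reactants: 17 (6S)-6-[(1R)-1,2-bis(acetyloxy)ethyl]-6-methyl-1,2-dioxan-3-yl acetate; 18 (4S)-4-isopropyl-3-propanoyl-1,3-thiazolidine-2-thione
Product: 20 (2R)-2-[(3R,6S)-6-[(1R)-1,2-bis(acetyloxy)ethyl]-6-methyl-1,2-dioxan-3-yl]-1-[(4S)-4-isopropyl-2-thioxo-1,3-thiazolidin-3-yl]propan-1-one, via chlorotitanium enolate 19 (not isolated)
Conditions: 18, TiCl4, iPr2NEt, CH2Cl2, −78 → −40 °C; then 17, SnCl4, −78 °C; aq NH4Cl
Reagents that add atoms: none
Why: Proposed new method: SnCl4 ionises the anomeric acetate to a six-membered peroxycarbenium ion that is captured by the chelated chlorotitanium (Z)-enolate 19 in an open transition state, the closest known reactions being additions of silyl ketene acetals to 3-alkoxy-1,2-dioxolanes and anti-selective Mukaiyama-type additions of N-acyl thiazolidinethione titanium enolates to acetals; the (4S)-isopropyl group shields one enolate face and sets (2R), while the anti topicity of such additions together with axial attack on the half-chair that keeps the bulky diacetoxyethyl group pseudo-equatorial places the new bond cis to that group and sets (3R), the C3 acetate mixture converging through the planar cation.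

Step 11
Reactants: 20 (2R)-2-[(3R,6S)-6-[(1R)-1,2-bis(acetyloxy)ethyl]-6-methyl-1,2-dioxan-3-yl]-1-[(4S)-4-isopropyl-2-thioxo-1,3-thiazolidin-3-yl]propan-1-one
Product: 21 methyl (2R)-2-[(3R,6S)-6-[(1R)-1,2-dihydroxyethyl]-6-methyl-1,2-dioxan-3-yl]propanoate
Conditions: K2CO3 (0.3 equiv), MeOH, 0 °C
Reagents that add atoms: methanol, CO
Why: Methanolysis (acyl transfer) of the activated N-acyl thiazolidinethione to the methyl ester with concurrent transesterification of the two acetates, run cold with catalytic base so that C2 is not epimerised and the ring is not opened by retro-oxa-Michael reaction.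

Step 12
Reactants: 21 methyl (2R)-2-[(3R,6S)-6-[(1R)-1,2-dihydroxyethyl]-6-methyl-1,2-dioxan-3-yl]propanoate
Product: 22 methyl (2R)-2-[(3R,6S)-6-formyl-6-methyl-1,2-dioxan-3-yl]propanoate
Conditions: NaIO4, THF/H2O, 0 °C → rt
Reagents that add atoms: none
Why: Malaprade glycol cleavage removes the terminal carbon and the now superfluous carbinol stereocentre and gives a non-enolisable α-peroxy aldehyde, C6 keeping its configuration.

Step 13
Reactants: 22 methyl (2R)-2-[(3R,6S)-6-formyl-6-methyl-1,2-dioxan-3-yl]propanoate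
Product: 23 methyl (2R)-2-[(3R,6S)-6-ethenyl-6-methyl-1,2-dioxan-3-yl]propanoate
Conditions: Ph3PCH3Br, KN(SiMe3)2, THF, 0 °C; ylide added to 22 at −78 °C, then 0 °C
Reagents that add atoms: methyltriphenylphosphonium bromide, C[P+](c1ccccc1)(c1ccccc1)c1ccccc1.[Br-]
Why: Wittig methylenation of a non-enolisable aldehyde, run cold with inverse addition so that the ylide does not enolise the ester, and no stereocentre is involved.

Step 14
Reactants: 23 methyl (2R)-2-[(3R,6S)-6-ethenyl-6-methyl-1,2-dioxan-3-yl]propanoate; 11 (4aR,8aS)-1,1,3,6-tetramethyl-1,4,4a,7,8,8a-hexahydronaphthalen-2-yl trifluoromethanesulfonate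
Product: 25 methyl (2R)-2-[(3R,6R)-6-methyl-6-{2-[(4aR,8aS)-1,1,3,6-tetramethyl-1,4,4a,7,8,8a-hexahydronaphthalen-2-yl]ethyl}-1,2-dioxan-3-yl]propanoate, via alkylborane 24 (not isolated)
Conditions: 9-BBN, THF, 0 °C → rt; then 11, PdCl2(dppf) (5 mol %), AsPh3 (10 mol %), K3PO4 (3 M aq), DMF/THF, rt → 40 °C, dark
Reagents that add atoms: none
Why: Anti-Markovnikov hydroboration puts boron on the terminal carbon and the B-alkyl Suzuki–Miyaura coupling joins it to the hindered enol triflate, a palladium cross-coupling of the kind that saturated 1,2-dioxanes tolerate, no stereocentre is touched (the C6 descriptor changes from S to R only through the priority change) and the product is the target.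

## Compound list

1 | (4S)-4-benzyl-3-propanoyl-1,3-oxazolidin-2-one | CCC(=O)N1[C@@H](Cc2ccccc2)COC1=O | starting material
2 | (Z)-1,3-dichloroprop-1-ene | ClC/C=C\Cl | starting material
3 | sodium (1Z)-1-[(4S)-4-benzyl-2-oxo-1,3-oxazolidin-3-yl]prop-1-en-1-olate (sodium enolate of 1) | C/C=C(\[O-])N1[C@@H](Cc2ccccc2)COC1=O.[Na+] | intermediate (not isolated)
4 | (4S)-4-benzyl-3-[(2R,4Z)-5-chloro-2-methylpent-4-enoyl]-1,3-oxazolidin-2-one | C[C@H](C/C=C\Cl)C(=O)N1[C@@H](Cc2ccccc2)COC1=O | intermediate
5 | (4S)-4-benzyl-3-[(2R,4Z)-2,6-dimethylhepta-4,6-dienoyl]-1,3-oxazolidin-2-one | C[C@H](C/C=C\C(C)=C)C(=O)N1[C@@H](Cc2ccccc2)COC1=O | intermediate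
6 | (2R,4Z)-N-methoxy-N,2,6-trimethylhepta-4,6-dienamide | C[C@H](C/C=C\C(C)=C)C(=O)N(C)OC | intermediate
7 | chloromagnesium (5R,7Z)-4-[methoxy(methyl)amino]-3,3,5,9-tetramethyldeca-1,7,9-trien-4-olate (tetrahedral chelate, C4 unassigned) | C[C@H](C/C=C\C(C)=C)C(O[Mg]Cl)(N(C)OC)C(C)(C)C=C | intermediate (not isolated)
8 | (5R,7Z)-3,3,5,9-tetramethyldeca-1,7,9-trien-4-one | C[C@H](C/C=C\C(C)=C)C(=O)C(C)(C)C=C | intermediate
9 | (3R,4aR,8aS)-1,1,3,6-tetramethyl-3,4,4a,7,8,8a-hexahydronaphthalen-2(1H)-one (cis-fused) | O=C1[C@H](C)C[C@@H]2C=C(C)CC[C@@H]2C1(C)C | intermediate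
10 | potassium (4aR,8aS)-1,1,3,6-tetramethyl-1,4,4a,7,8,8a-hexahydronaphthalen-2-olate | [K+].[O-]C1=C(C)C[C@@H]2C=C(C)CC[C@@H]2C1(C)C | intermediate (not isolated)
11 | (4aR,8aS)-1,1,3,6-tetramethyl-1,4,4a,7,8,8a-hexahydronaphthalen-2-yl trifluoromethanesulfonate | FC(F)(F)S(=O)(=O)OC1=C(C)C[C@@H]2C=C(C)CC[C@@H]2C1(C)C | intermediate
12 | geraniol, (2E)-3,7-dimethylocta-2,6-dien-1-ol | CC(C)=CCC/C(C)=C/CO | starting material
13 | [(2R,3R)-3-methyl-3-(4-methylpent-3-en-1-yl)oxiran-2-yl]methanol | OC[C@H]1O[C@]1(C)CCC=C(C)C | intermediate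
14 | (2R,3S)-3-hydroperoxy-3,7-dimethyloct-6-ene-1,2-diol | OC[C@@H](O)[C@@](C)(OO)CCC=C(C)C | intermediate
15 | (4S,5R)-4-hydroperoxy-5,6-dihydroxy-4-methylhexanal | OC[C@@H](O)[C@@](C)(OO)CCC=O | intermediate (not isolated)
16 | (6S)-6-[(1R)-1,2-dihydroxyethyl]-6-methyl-1,2-dioxan-3-ol (both C3 epimers) | OC[C@@H](O)[C@@]1(C)OOC(O)CC1 | intermediate (not isolated)
17 | (6S)-6-[(1R)-1,2-bis(acetyloxy)ethyl]-6-methyl-1,2-dioxan-3-yl acetate (both C3 epimers) | CC(=O)OC[C@@H](OC(C)=O)[C@@]1(C)OOC(OC(C)=O)CC1 | intermediate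
18 | (4S)-4-isopropyl-3-propanoyl-1,3-thiazolidine-2-thione | CCC(=O)N1[C@@H](C(C)C)CSC1=S | starting material
19 | trichlorotitanium (Z)-enolate of 18 | C/C=C(\O[Ti](Cl)(Cl)Cl)N1[C@@H](C(C)C)CSC1=S | intermediate (not isolated)
20 | (2R)-2-[(3R,6S)-6-[(1R)-1,2-bis(acetyloxy)ethyl]-6-methyl-1,2-dioxan-3-yl]-1-[(4S)-4-isopropyl-2-thioxo-1,3-thiazolidin-3-yl]propan-1-one | CC(C)[C@H]1CSC(=S)N1C(=O)[C@H](C)[C@H]2CC[C@@](C)([C@H](OC(C)=O)COC(C)=O)OO2 | intermediate
21 | methyl (2R)-2-[(3R,6S)-6-[(1R)-1,2-dihydroxyethyl]-6-methyl-1,2-dioxan-3-yl]propanoate | COC(=O)[C@H](C)[C@H]1CC[C@@](C)([C@H](O)CO)OO1 | intermediate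
22 | methyl (2R)-2-[(3R,6S)-6-formyl-6-methyl-1,2-dioxan-3-yl]propanoate | COC(=O)[C@H](C)[C@H]1CC[C@@](C)(C=O)OO1 | intermediate
23 | methyl (2R)-2-[(3R,6S)-6-ethenyl-6-methyl-1,2-dioxan-3-yl]propanoate | COC(=O)[C@H](C)[C@H]1CC[C@@](C)(C=C)OO1 | intermediate
24 | methyl (2R)-2-[(3R,6R)-6-[2-(9-borabicyclo[3.3.1]nonan-9-yl)ethyl]-6-methyl-1,2-dioxan-3-yl]propanoate | COC(=O)[C@H](C)[C@H]1CC[C@@](C)(CCB2C3CCCC2CCC3)OO1 | intermediate (not isolated)
25 | methyl (2R)-2-[(3R,6R)-6-methyl-6-{2-[(4aR,8aS)-1,1,3,6-tetramethyl-1,4,4a,7,8,8a-hexahydronaphthalen-2-yl]ethyl}-1,2-dioxan-3-yl]propanoate | COC(=O)[C@H](C)[C@H]1CC[C@@](C)(CCC2=C(C)C[C@@H]3C=C(C)CC[C@@H]3C2(C)C)OO1 | target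

## Step count and weak points

Total step count: 14. Longest linear sequence: 8 steps (12 → 25, steps 7–14); the other branch (1 → 11) has 6 steps before the union in step 14.

Step 5 (intramolecular Diels–Alder reaction of 8). The dienophile is unactivated and a Z-diene can isomerise by a [1,5]-hydrogen shift at the temperature needed. The fallback activates the dienophile with a traceless sulfone. It sets out from Weinreb amide 6. Acylation of the lithium aza-enolate of isobutyraldehyde N-cyclohexylimine (LiN(iPr)2, THF, −78 °C) gives the keto imine (4R,6Z)-1-(cyclohexylimino)-2,2,4,8-tetramethylnona-6,8-dien-3-one F1. Aqueous oxalic acid releases the keto aldehyde (4R,6Z)-2,2,4,8-tetramethyl-3-oxonona-6,8-dienal F2. Horner–Wadsworth–Emmons reaction with diethyl [(phenylsulfonyl)methyl]phosphonate (LiCl, iPr2NEt, MeCN) gives the vinyl sulfone (1E,5R,7Z)-3,3,5,9-tetramethyl-1-(phenylsulfonyl)deca-1,7,9-trien-4-one F3. This cyclises at 80–110 °C through the same cis-only transition state to the sulfonyl decalone (3R,4aR,8R,8aS)-1,1,3,6-tetramethyl-8-(phenylsulfonyl)-3,4,4a,7,8,8a-hexahydronaphthalen-2(1H)-one F4. Reductive desulfonylation (sodium amalgam Na/Hg, Na2HPO4, MeOH, −20 °C) returns to the route at ketone 9.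

Step 10 (enolate addition to the peroxycarbenium ion). The reaction is new, the acetates and the peroxide must survive two Lewis acids, and the C3 selectivity of a cyclic cation is the least certain stereochemical call in the route. The fallback forms the C3–O bond last by an oxa-Michael reaction. It sets out from 14. Ozonolysis as in step 9 without acetylation, then Wittig reaction of the peroxy-hemiacetal 16 (through its open form 15) with methyl 2-(triphenylphosphoranylidene)propanoate, gives the hydroperoxy enoate methyl (2E,6S,7R)-6-hydroperoxy-7,8-dihydroxy-2,6-dimethyloct-2-enoate F5. Et2NH in CF3CH2OH closes the dioxane by intramolecular conjugate addition of the hydroperoxide. This step is not stereocontrolled at C2 and C3, so the diastereomers are separated by chromatography; the route is rejoined at diol ester 21.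

Step 14 (hydroboration and B-alkyl Suzuki coupling). The alkylborane or zerovalent palladium may attack the O–O bond, and the triflate is flanked by a quaternary carbon. The fallback joins the halves through an alkyne. It sets out from aldehyde 22. Ohira–Bestmann homologation (dimethyl (1-diazo-2-oxopropyl)phosphonate, K2CO3, MeOH, 0 °C) gives the alkyne methyl (2R)-2-[(3R,6S)-6-ethynyl-6-methyl-1,2-dioxan-3-yl]propanoate F6. Sonogashira coupling with triflate 11 (PdCl2(PPh3)2, CuI, iPr2NH, THF, rt) gives the enyne methyl (2R)-2-[(3R,6S)-6-methyl-6-{[(4aR,8aS)-1,1,3,6-tetramethyl-1,4,4a,7,8,8a-hexahydronaphthalen-2-yl]ethynyl}-1,2-dioxan-3-yl]propanoate F7. Diimide (potassium azodicarboxylate KO2CN=NCO2K, AcOH, MeOH) saturates the alkyne and the resulting disubstituted alkene but not the tetrasubstituted or trisubstituted ring alkenes, and gives target 25.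

## Further compounds

F1 | step 5 | (4R,6Z)-1-(cyclohexylimino)-2,2,4,8-tetramethylnona-6,8-dien-3-one | C[C@H](C/C=C\C(C)=C)C(=O)C(C)(C)C=NC1CCCCC1
F2 | step 5 | (4R,6Z)-2,2,4,8-tetramethyl-3-oxonona-6,8-dienal | C[C@H](C/C=C\C(C)=C)C(=O)C(C)(C)C=O
F3 | step 5 | (1E,5R,7Z)-3,3,5,9-tetramethyl-1-(phenylsulfonyl)deca-1,7,9-trien-4-one | C[C@H](C/C=C\C(C)=C)C(=O)C(C)(C)/C=C/S(=O)(=O)c1ccccc1
F4 | step 5 | (3R,4aR,8R,8aS)-1,1,3,6-tetramethyl-8-(phenylsulfonyl)-3,4,4a,7,8,8a-hexahydronaphthalen-2(1H)-one | O=C1[C@H](C)C[C@@H]2C=C(C)C[C@@H](S(=O)(=O)c3ccccc3)[C@@H]2C1(C)C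
F5 | step 10 | methyl (2E,6S,7R)-6-hydroperoxy-7,8-dihydroxy-2,6-dimethyloct-2-enoate | COC(=O)/C(C)=C/CC[C@](C)(OO)[C@H](O)CO
F6 | step 14 | methyl (2R)-2-[(3R,6S)-6-ethynyl-6-methyl-1,2-dioxan-3-yl]propanoate | COC(=O)[C@H](C)[C@H]1CC[C@@](C)(C#C)OO1
F7 | step 14 | methyl (2R)-2-[(3R,6S)-6-methyl-6-{[(4aR,8aS)-1,1,3,6-tetramethyl-1,4,4a,7,8,8a-hexahydronaphthalen-2-yl]ethynyl}-1,2-dioxan-3-yl]propanoate | COC(=O)[C@H](C)[C@H]1CC[C@@](C)(C#CC2=C(C)C[C@@H]3C=C(C)CC[C@@H]3C2(C)C)OO1
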